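**Plan**

1. Retrosynthesis: the last cut is the O–CH2 bond of a fluoride-labile 2-(trimethylsilyl)ethyl ether on one ortho oxygen. Ring A is then opened at C1–C2 and C5–C6 (C1 = the benzoyl-bearing carbon), giving a four-carbon 1,3-dimethoxy-1-silyloxy diene (C2–C5) and a two-carbon β-alkoxy ynone (C6–C1).
2. Enabling feature: in ring A the run C2(OH)–C3(prenyl)–C4(OMe)–C5(prenyl) is the chain of an α,γ-diprenylated acetoacetate enol ether, and C6(O)–C1(COPh) is an oxygenated acetylenic ketone. All three ring oxygens therefore arrive at the right oxidation level and the ring aromatises by loss of methanol alone.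
3. Forward, diene branch: methyl acetoacetate is prenylated at the γ- and then the α-carbon, O-methylated and converted into the silyl ketene acetal, so both prenyl groups and the C4 methoxy group are in place before the ring exists.
4. Forward, ynone branch and union: trichloroethylene and 2-(trimethylsilyl)ethanol give a lithium alkynyl ether that is benzoylated. Ring A, the only ring formed, closes in step 7, and fluoride then frees the second phenol.
5. Stereochemistry: the target has no stereocentre and no stereogenic double bond. The only geometry of consequence is the (3Z) enol ether of the diene, set by allylic strain during γ-deprotonation and consumed in the ring closure.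

Key step: step 7

Remark on the chemistry: the ynol ether carries a 2-(trimethylsilyl)ethyl group rather than a simple alkyl group. Once one ortho phenol chelates the ketone, a second ortho alkyl ether is no longer cleaved by BCl3 under mild chelation control, and harsher Lewis acids would attack the prenyl groups; fluoride removes the silylethyl group without acid.

**Route**

Step 1
Reactants: 1 methyl acetoacetate; 2 1-bromo-3-methylbut-2-ene (prenyl bromide)
Product: 3 methyl 7-methyl-3-oxooct-6-enoate
Conditions: NaH, THF, 0 °C; n-BuLi, 0 °C; 2, 0 to 25 °C; aq. HCl
Reagents that add atoms: none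
Why: Acetoacetate dianion alkylation: after double deprotonation the terminal carbanion is the more nucleophilic site and is alkylated selectively by the allylic bromide in an SN2 reaction, while the stabilised enolate stays untouched until the quench.

Step 2
Reactants: 3 methyl 7-methyl-3-oxooct-6-enoate; 2 1-bromo-3-methylbut-2-ene
Product: 4 methyl 7-methyl-2-(3-methylbut-2-enyl)-3-oxooct-6-enoate (racemic)
Conditions: K2CO3, acetone, 56 °C
Reagents that add atoms: none
Why: Acetoacetic ester C-alkylation: the enolate formed reversibly with K2CO3 reacts at carbon with the soft allylic bromide and one equivalent of 2 limits dialkylation; the new stereocentre is formed racemic and disappears in step 3.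

Step 3
Reactants: 4 methyl 7-methyl-2-(3-methylbut-2-enyl)-3-oxooct-6-enoate
Product: 5 methyl (2E)-3-methoxy-7-methyl-2-(3-methylbut-2-enyl)octa-2,6-dienoate
Conditions: NaH, THF–DMPU, 0 °C; Me2SO4, 0 to 25 °C
Reagents that add atoms: dimethyl sulfate, COS(=O)(=O)OC
Why: Enolate O-alkylation: the dissociated sodium enolate of an α-substituted β-keto ester in a dipolar aprotic medium should react with the hard electrophile dimethyl sulfate at the ketone oxygen, and its extended conformation should place the methoxy group anti to the ester, which leaves the C4 methylene syn to the carbonyl for step 4 (a 2Z isomer, if formed, is carried along because this double bond becomes a single bond in the diene).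

Step 4
Reactants: 5 methyl (2E)-3-methoxy-7-methyl-2-(3-methylbut-2-enyl)octa-2,6-dienoate
Product: 6 (3Z)-1,3-dimethoxy-7-methyl-2-(3-methylbut-2-enyl)-1-(trimethylsilyloxy)octa-1,3,6-triene
Conditions: LiN(i-Pr)2, THF, −78 °C; Me3SiCl, −78 to 0 °C; non-aqueous work-up (pentane, filtration), used crude
Reagents that add atoms: chlorotrimethylsilane, C[Si](C)(C)Cl
Why: Kinetic γ-deprotonation of the β-methoxy enoate and O-silylation of the extended ester dienolate (the standard preparation of Brassard-type dienes); only the C4 protons are vinylogous to the ester, and allylic strain against the fully substituted C2 should turn the C4 side chain away from C2, giving the (3Z) geometry needed for the s-cis conformer (the ketene acetal geometry is immaterial).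

Step 5
Reactants: 7 trichloroethylene; 8 2-(trimethylsilyl)ethanol
Product: 9 (E)-1,2-dichloro-1-[2-(trimethylsilyl)ethoxy]ethene
Conditions: NaH, THF, 0 to 25 °C; 7, −40 to 25 °C
Reagents that add atoms: none
Why: Base-mediated conversion of trichloroethylene into dichloroacetylene and anti addition of the alkoxide to it (the established route to 1,2-dichlorovinyl ethers) fixes the E geometry; the sodium rather than the potassium alkoxide is used so that Peterson-type fragmentation of the β-silyl alkoxide is not an issue.

Step 6
Reactants: 9 (E)-1,2-dichloro-1-[2-(trimethylsilyl)ethoxy]ethene; 10 N-methoxy-N-methylbenzamide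
Product: 12 1-phenyl-3-[2-(trimethylsilyl)ethoxy]prop-2-yn-1-one, via lithium 2-(trimethylsilyl)ethoxyacetylide 11 (not isolated)
Conditions: n-BuLi (2.2 equiv), THF, −78 to −40 °C; 10, −78 to 0 °C; inverse quench into cold 0.5 M aq. HCl
Reagents that add atoms: none
Why: Two equivalents of n-BuLi convert the dichlorovinyl ether by dehydrochlorination and chlorine–lithium exchange into lithium alkynyl ether 11, whose addition to the N-methoxy-N-methyl amide stops at the ketone stage because the chelated adduct does not collapse before the quench (Weinreb ketone synthesis); the cold acidic quench keeps the liberated hydroxylamine protonated so that it cannot add to the ynone.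

Step 7
Reactants: 6 (3Z)-1,3-dimethoxy-7-methyl-2-(3-methylbut-2-enyl)-1-(trimethylsilyloxy)octa-1,3,6-triene; 12 1-phenyl-3-[2-(trimethylsilyl)ethoxy]prop-2-yn-1-one
Product: 15 [2-hydroxy-4-methoxy-3,5-bis(3-methylbut-2-enyl)-6-[2-(trimethylsilyl)ethoxy]phenyl](phenyl)methanone, via cyclohexa-1,4-diene cycloadduct 13 (not isolated), via aryl trimethylsilyl ether 14 (not isolated)
Conditions: 6 (1.5 equiv), PhMe, 25 to 60 °C; then 1 M aq. HCl, THF, 0 °C
Reagents that add atoms: none
Why: Proposed new method: the silyl ketene acetal diene 6 should bond through its γ-carbon (diene C4) to the oxygen-bearing β-carbon of the push–pull ynone 12 and through C1 to the α-carbon, so that ring A closes as cyclohexa-1,4-diene 13 either by a strongly asynchronous (4+2) cycloaddition or, in the stepwise limit, by vinylogous Mukaiyama–Michael addition followed by 6-(enolexo)-exo-trig attack of the allenolate carbon on the silyloxycarbenium carbon. Adduct 13 holds a mixed methyl silyl ketal carbon para to a doubly allylic C–H and should aromatise by 1,4-loss of methanol to silyl ether 14, which dilute acid hydrolyses to the ketone-chelated phenol 15. The closest known reaction type is the Diels–Alder and aromatisation sequence of Brassard-type 1,3-dialkoxy-1-silyloxybutadienes with acetylenic ketones and esters; a β-alkoxy ynone and a 2,4-dialkylated diene have not been combined in it. No stereocentre is created in 15, since the two sp3 ring carbons of 13 are erased on aromatisation. The step needs the diene γ-carbon to meet the O-substituted alkyne carbon, and this is secured because the carbonyl and the alkoxy group polarise the triple bond in the same sense, making the β-carbon the electrophilic partner for the most nucleophilic diene terminus. The (3Z) geometry keeps hydrogen on the inside of the s-cis diene, and the temperature is kept below that at which the ynol ether fragments by retro-ene loss.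

Step 8
Reactants: 15 [2-hydroxy-4-methoxy-3,5-bis(3-methylbut-2-enyl)-6-[2-(trimethylsilyl)ethoxy]phenyl](phenyl)methanone
Product: 16 (2,6-dihydroxy-4-methoxy-3,5-bis(3-methylbut-2-enyl)phenyl)(phenyl)methanone
Conditions: Bu4NF, THF, 25 to 60 °C; aq. NH4Cl
Reagents that add atoms: none
Why: Fluoride-induced cleavage of a 2-(trimethylsilyl)ethyl aryl ether: attack at silicon triggers β-elimination to ethene, Me3SiF and the phenoxide, which is protonated on work-up, while the prenyl groups, the methyl ether and the ketone are inert to fluoride.

**Compound list**

1 | methyl acetoacetate | COC(=O)CC(C)=O | starting material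
2 | 1-bromo-3-methylbut-2-ene (prenyl bromide) | CC(C)=CCBr | starting material
3 | methyl 7-methyl-3-oxooct-6-enoate | COC(=O)CC(=O)CCC=C(C)C | intermediate
4 | methyl 7-methyl-2-(3-methylbut-2-enyl)-3-oxooct-6-enoate (racemic) | COC(=O)C(CC=C(C)C)C(=O)CCC=C(C)C | intermediate
5 | methyl (2E)-3-methoxy-7-methyl-2-(3-methylbut-2-enyl)octa-2,6-dienoate | COC(=O)/C(CC=C(C)C)=C(/OC)CCC=C(C)C | intermediate
6 | (3Z)-1,3-dimethoxy-7-methyl-2-(3-methylbut-2-enyl)-1-(trimethylsilyloxy)octa-1,3,6-triene (ketene acetal geometry not defined) | COC(O[Si](C)(C)C)=C(CC=C(C)C)/C(OC)=C/CC=C(C)C | intermediate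
7 | trichloroethylene | ClC=C(Cl)Cl | starting material
8 | 2-(trimethylsilyl)ethanol | C[Si](C)(C)CCO | starting material
9 | (E)-1,2-dichloro-1-[2-(trimethylsilyl)ethoxy]ethene | C[Si](C)(C)CCO/C(Cl)=C\Cl | intermediate
10 | N-methoxy-N-methylbenzamide | CON(C)C(=O)c1ccccc1 | starting material
11 | lithium [2-(trimethylsilyl)ethoxy]acetylide | [Li]C#COCC[Si](C)(C)C | intermediate
12 | 1-phenyl-3-[2-(trimethylsilyl)ethoxy]prop-2-yn-1-one | C[Si](C)(C)CCOC#CC(=O)c1ccccc1 | intermediate
13 | [4,6-dimethoxy-3,5-bis(3-methylbut-2-enyl)-2-[2-(trimethylsilyl)ethoxy]-6-(trimethylsilyloxy)cyclohexa-1,4-dien-1-yl](phenyl)methanone (mixture of diastereomers) | COC1(O[Si](C)(C)C)C(CC=C(C)C)=C(OC)C(CC=C(C)C)C(OCC[Si](C)(C)C)=C1C(=O)c1ccccc1 | intermediate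
14 | [4-methoxy-3,5-bis(3-methylbut-2-enyl)-2-[2-(trimethylsilyl)ethoxy]-6-(trimethylsilyloxy)phenyl](phenyl)methanone | C[Si](C)(C)CCOc1c(CC=C(C)C)c(OC)c(CC=C(C)C)c(O[Si](C)(C)C)c1C(=O)c1ccccc1 | intermediate
15 | [2-hydroxy-4-methoxy-3,5-bis(3-methylbut-2-enyl)-6-[2-(trimethylsilyl)ethoxy]phenyl](phenyl)methanone | C[Si](C)(C)CCOc1c(CC=C(C)C)c(OC)c(CC=C(C)C)c(O)c1C(=O)c1ccccc1 | intermediate
16 | (2,6-dihydroxy-4-methoxy-3,5-bis(3-methylbut-2-enyl)phenyl)(phenyl)methanone | COc1c(CC=C(C)C)c(O)c(C(=O)c2ccccc2)c(O)c1CC=C(C)C | target

**Step count and risks**

Total steps: 8. Longest linear sequence: 6 steps (steps 1, 2, 3, 4, 7, 8); the ynone branch (steps 5 and 6) joins at step 7.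

Steps most likely to fail:

Step 7. The addition may stop after the first C–C bond at an open-chain Michael stage, or the ketene acetal double bond may add to the ynone in a (2+2) sense. The ynol ether may fragment by retro-ene loss on warming, and the adduct may lose silanol instead of methanol. The fallback uses known chemistry and buys ring A instead of building it. It sets out from prenyl bromide 2: commercial 2,4,6-trihydroxybenzophenone is C-prenylated twice with 2 (aqueous KOH, 0 °C) to give 2,4,6-trihydroxy-3,5-bis(3-methylbut-2-enyl)benzophenone F1. The para hydroxyl, the only one that cannot hydrogen-bond to the ketone and the most acidic, is then methylated (one equivalent of Me2SO4, K2CO3, acetone, or Me3SiCHN2 in MeOH–PhMe). This returns to the route at target 16.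

Step 6. The liberated N,O-dimethylhydroxylamine may add in conjugate fashion to the ynone during the quench, or the ynol ether may be hydrated by the acid used to suppress that addition. The fallback introduces the benzoyl carbon at the alcohol oxidation level. It sets out from dichlorovinyl ether 9: lithium acetylide 11, generated as before, is added to benzaldehyde to give racemic 1-phenyl-3-[2-(trimethylsilyl)ethoxy]prop-2-yn-1-ol F2 after a neutral quench. Oxidation with activated MnO2 in CH2Cl2 under neutral conditions returns to the route at ynone 12.

Step 3. C-methylation of the tetrasubstituted enolate may compete with O-methylation. The fallback reaches the enol ether by ketal formation and elimination instead of enolate alkylation. It sets out from keto ester 4: HC(OMe)3 in MeOH with catalytic camphorsulfonic acid at 25 °C gives methyl 3,3-dimethoxy-7-methyl-2-(3-methylbut-2-enyl)oct-6-enoate F3. Heating F3 with catalytic pyridinium p-toluenesulfonate in PhMe while distilling off methanol returns to the route at enol ether 5; a regioisomeric enol ether, if formed, would give the same dienolate in step 4.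

**Further compounds**

F1 | step 7 | 2,4,6-trihydroxy-3,5-bis(3-methylbut-2-enyl)benzophenone | Oc1c(CC=C(C)C)c(O)c(C(=O)c2ccccc2)c(O)c1CC=C(C)C
F2 | step 6 | 1-phenyl-3-[2-(trimethylsilyl)ethoxy]prop-2-yn-1-ol (racemic) | C[Si](C)(C)CCOC#CC(O)c1ccccc1
F3 | step 3 | methyl 3,3-dimethoxy-7-methyl-2-(3-methylbut-2-enyl)oct-6-enoate | COC(=O)C(CC=C(C)C)C(OC)(OC)CCC=C(C)C
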